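**Plan**
1. Retrosynthesis: after removal of the ester and the O16 silyl ether, ring A is a cyclohexene whose C3=C4 double bond lies across the ring from the fusion bond C5–C10. This is a Diels–Alder retron, so C5–C10 and C1–C2 are cut together to give an open-chain triene: diene C2=C3–C4=C5, dienophile C1=C10, four-carbon tether C6–C9 (the future ring B).
2. The dienophile carries a phenylsulfonyl group on C1 as activator; it is removed together with the O15 benzyl group in one dissolving-metal step.
3. The triene is cut at C5–C6 (B-alkyl Suzuki–Miyaura coupling with an (E)-enol triflate), at C9–C11 (lactone enolate alkylation) and at C12–C13 (auxiliary allylation).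
4. Forward: side-chain iodide → double alkylation of (S)-4-methyloxolan-2-one → lactone transposition and methylenation → coupling, diene, vinyl sulfone → intramolecular Diels–Alder reaction closing rings A and B in one step → desulfonylation/debenzylation, acylation, desilylation.
5. Stereochemistry: C13 from the oxazolidinone auxiliary, C8 from the chiral pool, C9 by alkylation anti to the C8 methyl, C5 and C10 in the cycloaddition from the (E)-C4=C5 geometry and the C8/C9 centres.

Key step: step 20

Remark: clerodane numbering of the target is used for every intermediate (decalin C1–C10 with fusion carbons C5 and C10; C17 on C8, C18 on C4, C19 on C5, C20 on C9; side chain C11–C16 on C9, C13 bearing C16, ester oxygen on C15). TBS = tert-butyldimethylsilyl, Bn = benzyl, SC = (3R)-5-(benzyloxy)-3-{[(tert-butyldimethylsilyl)oxy]methyl}pentyl. (S)-4-Methyloxolan-2-one and (R)-4-benzyloxazolidin-2-one are assumed to be purchasable.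

**Route**

Step 1
Reactants: 1 4-(benzyloxy)butanoic acid; 2 (4R)-4-benzyl-1,3-oxazolidin-2-one
Product: 3 (4R)-4-benzyl-3-[4-(benzyloxy)butanoyl]-1,3-oxazolidin-2-one
Conditions: DCC, DMAP (cat.), CH2Cl2, 0 °C → rt
Reagents that add atoms: none
Why: Carbodiimide-mediated N-acylation (DMAP acyl transfer) of the oxazolidinone by the acid should give the imide directly; no stereocentre is formed.

Step 2
Reactants: 3 (4R)-4-benzyl-3-[4-(benzyloxy)butanoyl]-1,3-oxazolidin-2-one
Product: 4 (4R)-4-benzyl-3-[(2R)-2-[2-(benzyloxy)ethyl]pent-4-enoyl]-1,3-oxazolidin-2-one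
Conditions: NaN(SiMe3)2, THF, −78 °C; allyl iodide, −78 → −45 °C
Reagents that add atoms: allyl iodide C=CCI
Why: Evans auxiliary alkylation: the chelated (Z)-sodium enolate is allylated on the face away from the C4 benzyl group, which sets C13 as (R) and brings in C12 and C11.

Step 3
Reactants: 4 allylated imide
Product: 5 (2R)-2-[2-(benzyloxy)ethyl]pent-4-en-1-ol
Conditions: LiBH4, Et2O, H2O (1 equiv), 0 °C
Reagents that add atoms: none
Why: Reductive cleavage of the N-acyl oxazolidinone (hydride attack at the exocyclic carbonyl) releases the C16 primary alcohol without touching C13 and returns the auxiliary.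

Step 4
Reactants: 5 (2R)-2-[2-(benzyloxy)ethyl]pent-4-en-1-ol
Product: 6 {[(2R)-2-[2-(benzyloxy)ethyl]pent-4-en-1-yl]oxy}(tert-butyl)dimethylsilane
Conditions: TBSCl, imidazole, DMF, rt
Reagents that add atoms: tert-butyldimethylsilyl chloride CC(C)(C)[Si](C)(C)Cl
Why: Standard silylation of a primary alcohol; the O16 silyl ether is orthogonal to the O15 benzyl ether and is kept to the last step.

Step 5
Reactants: 6 silyl ether alkene
Product: 8 (3R)-5-(benzyloxy)-3-{[(tert-butyldimethylsilyl)oxy]methyl}pentan-1-ol, via aldehyde 7 (not isolated)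
Conditions: O3, CH2Cl2/MeOH, −78 °C; then NaBH4, −78 → 0 °C
Reagents that add atoms: ozone [O-][O+]=O
Why: Ozonolysis of the only alkene removes the surplus terminal carbon and in situ borohydride reduction of aldehyde 7 gives the C11 alcohol, the benzyl and silyl ethers being inert under these conditions.

Step 6
Reactants: 8 (3R)-5-(benzyloxy)-3-{[(tert-butyldimethylsilyl)oxy]methyl}pentan-1-ol
Product: 9 {[(2S)-2-[2-(benzyloxy)ethyl]-4-iodobutyl]oxy}(tert-butyl)dimethylsilane
Conditions: I2, PPh3, imidazole, CH2Cl2, 0 °C → rt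
Reagents that add atoms: iodine II
Why: Appel-type iodination (iodophosphonium activation, SN2 by iodide) of the unhindered primary alcohol; C13 is not involved and only its descriptor changes.

Step 7
Reactants: 10 (4S)-4-methyloxolan-2-one
Product: 11 (3S,4S)-3,4-dimethyloxolan-2-one
Conditions: LiN(i-Pr)2, THF, −78 °C; MeI
Reagents that add atoms: iodomethane CI
Why: Alkylation of the lactone lithium enolate with iodomethane anti to the C4 methyl group (trans product); this centre is planarised again in step 8, so only the C8 centre from the chiral pool matters.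

Step 8
Reactants: 11 (3S,4S)-3,4-dimethyloxolan-2-one; 9 side-chain iodide
Product: 12 (3S,4S)-3-SC-3,4-dimethyloxolan-2-one
Conditions: LiN(i-Pr)2, THF, −78 °C; then 9, DMPU, −78 → −20 °C
Reagents that add atoms: none
Why: Enolate alkylation (SN2) forming the quaternary centre: iodide 9 attacks the trisubstituted lactone enolate anti to the adjacent C8 methyl group, so the chain ends trans and C20 cis to C17, the C9 (S) configuration of the target.

Step 9
Reactants: 12 quaternary lactone
Product: 13 (2S,3S)-2-SC-2,3-dimethylbutane-1,4-diol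
Conditions: LiAlH4, THF, 0 °C → rt
Reagents that add atoms: none
Why: Hydride reduction of the lactone to the 1,4-diol; the ethers and both stereocentres are untouched.

Step 10
Reactants: 13 diol
Product: 14 (3S,4S)-4-SC-3,4-dimethyloxolan-2-one
Conditions: [Cu(MeCN)4]OTf (cat.), 2,2'-bipyridine, TEMPO (cat.), N-methylimidazole, air, MeCN, rt
Reagents that add atoms: none
Why: Copper/nitroxyl aerobic oxidative lactonisation, in which the less hindered C7 hydroxyl is oxidised in preference to the neopentyl C10 hydroxyl and the resulting lactol is oxidised on, so that the carbonyl is transposed from C10 to C7 without protecting groups.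

Step 11
Reactants: 14 transposed lactone
Product: 15 (3S,4S)-4-SC-3,4-dimethyloxolan-2-ol (anomer mixture)
Conditions: i-Bu2AlH, CH2Cl2, −78 °C
Reagents that add atoms: none
Why: Partial reduction of a lactone to the lactol by one hydride transfer at low temperature, the tetrahedral aluminium alkoxide being stable until work-up.

Step 12
Reactants: 15 lactol
Product: 16 (2S,3R)-2-SC-2,3-dimethylpent-4-en-1-ol
Conditions: Ph3PCH3Br, KOt-Bu, THF, 0 °C → rt
Reagents that add atoms: methyltriphenylphosphonium bromide C[P+](c1ccccc1)(c1ccccc1)c1ccccc1.[Br-]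
Why: Wittig methylenation of the open hydroxy aldehyde form of the lactol gives the C7=C6 vinyl group and frees the C10 hydroxyl; excess ylide under mild conditions limits epimerisation at C8.

Step 13
Reactants: 17 methyl 2-methyl-3-oxobutanoate
Product: 18 methyl (2E)-2-methyl-3-{[(trifluoromethyl)sulfonyl]oxy}but-2-enoate
Conditions: Tf2O, aq. Me4NOH, hexanes, 5 °C
Reagents that add atoms: trifluoromethanesulfonic anhydride O=S(=O)(OS(=O)(=O)C(F)(F)F)C(F)(F)F
Why: O-Sulfonylation of the non-chelated tetramethylammonium enolate under biphasic conditions should favour the (E)-enol triflate (triflate trans to the ester), the geometry that later places C6 trans to C3.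

Step 14
Reactants: 16 vinyl alcohol; 18 (E)-enol triflate
Product: 20 methyl (2E,6R,7S,10R)-12-(benzyloxy)-10-{[(tert-butyldimethylsilyl)oxy]methyl}-7-(hydroxymethyl)-2,3,6,7-tetramethyldodec-2-enoate, via C6-alkylborane 19 (not isolated)
Conditions: 9-BBN (2.5 equiv), THF, 0 °C → rt; then 18, PdCl2(dppf) (cat.), AsPh3, K3PO4 (aq.), DMF, 50 °C
Reagents that add atoms: none
Why: Anti-Markovnikov hydroboration of the terminal alkene puts boron on C6 and B-alkyl Suzuki–Miyaura coupling (oxidative addition of the triflate to zerovalent palladium, transmetalation, reductive elimination) forms C5–C6 with retention of the alkene geometry; the free hydroxyl only consumes one equivalent of borane as a borinate.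

Step 15
Reactants: 20 hydroxy enoate
Product: 21 (2E,6R,7S,10R)-12-(benzyloxy)-10-{[(tert-butyldimethylsilyl)oxy]methyl}-7-(hydroxymethyl)-2,3,6,7-tetramethyldodec-2-en-1-ol
Conditions: i-Bu2AlH (excess), CH2Cl2, −78 → −20 °C
Reagents that add atoms: none
Why: 1,2-Reduction of the unsaturated ester by two hydride transfers gives the allylic alcohol without touching the tetrasubstituted alkene.

Step 16
Reactants: 21 allylic diol
Product: 22 (2E,6R,7S,10R)-12-(benzyloxy)-10-{[(tert-butyldimethylsilyl)oxy]methyl}-7-(hydroxymethyl)-2,3,6,7-tetramethyldodec-2-enal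
Conditions: MnO2, CH2Cl2, rt
Reagents that add atoms: none
Why: MnO2 oxidises only the allylic alcohol (selectivity for activated alcohols) and leaves the saturated neopentyl C10 hydroxyl.

Step 17
Reactants: 22 enal
Product: 23 (2S,3R,6E)-2-SC-2,3,6,7-tetramethylnona-6,8-dien-1-ol
Conditions: Ph3PCH3Br, KOt-Bu, THF, −78 → 0 °C
Reagents that add atoms: methyltriphenylphosphonium bromide C[P+](c1ccccc1)(c1ccccc1)c1ccccc1.[Br-]
Why: Wittig methylenation of the hindered enal completes the C2=C3–C4=C5 diene; low temperature and short contact time are used so that the C4=C5 geometry is kept.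

Step 18
Reactants: 23 diene alcohol
Product: 24 (2S,3R,6E)-2-SC-2,3,6,7-tetramethylnona-6,8-dienal
Conditions: Dess–Martin periodinane, NaHCO3, CH2Cl2, 0 °C → rt
Reagents that add atoms: none
Why: Dess–Martin oxidation of the neopentyl alcohol under buffered conditions tolerated by the diene; the aldehyde has no α-hydrogen and cannot epimerise.

Step 19
Reactants: 24 dienal
Product: 25 {[(1E,3S,4R,7E)-3-SC-3,4,7,8-tetramethyldeca-1,7,9-trien-1-yl]sulfonyl}benzene
Conditions: (EtO)2P(O)CH2SO2Ph, NaH, THF, 0 °C → rt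
Reagents that add atoms: diethyl [(phenylsulfonyl)methyl]phosphonate CCOP(=O)(CS(=O)(=O)c1ccccc1)OCC
Why: Horner–Wadsworth–Emmons olefination with the sulfonyl-stabilised phosphonate anion gives the (E)-vinyl sulfone, installing C1 and the activating group on the dienophile.

Step 20
Reactants: 25 (E)-vinyl sulfone triene
Product: 26 (1S,2R,4aR,8R,8aR)-1-SC-1,2,4a,5-tetramethyl-8-(phenylsulfonyl)-1,2,3,4,4a,7,8,8a-octahydronaphthalene
Conditions: PhMe (dilute), BHT, 160 °C, sealed tube
Reagents that add atoms: none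
Why: Thermal, concerted but asynchronous [4+2] cycloaddition of normal electron demand between the electron-rich C2=C3–C4=C5 diene and the sulfonyl-activated C1=C10 alkene; the closest known reaction type is the type 1 intramolecular Diels–Alder reaction of sulfonyl- or ester-activated 1,7,9-decatrienes. Ring A closes through the two new bonds C5–C10 and C1–C2 of the cycloaddition, and ring B closes at the same moment as the six-membered ring spanned by the C6–C9 tether, in a chair-like arrangement with the tether exo and the sulfonyl group endo (anti, trans-fused mode). C5 and C10 are set by the (E) geometry of the C4=C5 bond (C6 outside, C19 inside) together with this anti transition state, which puts H10 and C19 trans; the diene face is chosen by the existing centres, the C8 methyl staying equatorial and the smaller C9 substituent (C20) taking the axial site syn to C19; C1 (sulfonyl cis to H10, from the E alkene) is lost in step 21. The step needs trans- over cis-fusion and one diene face: because C9 is quaternary, the syn (cis-fused) arrangements would force diene carbon C4 or C1 axial against a C9 substituent, whereas the anti one pairs only the two methyl groups. The sulfonyl group lowers the barrier so that cyclisation should outrun the [1,5]-hydrogen shift open to a diene with an inside methyl group.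

Step 21
Reactants: 26 sulfonyl decalin
Product: 27 (3R)-3-{[(tert-butyldimethylsilyl)oxy]methyl}-5-[(1S,2R,4aR,8aR)-1,2,4a,5-tetramethyl-1,2,3,4,4a,7,8,8a-octahydronaphthalen-1-yl]pentan-1-ol
Conditions: Na, NH3(l), THF, −78 °C; then NH4Cl
Reagents that add atoms: none
Why: Dissolving-metal reduction: single-electron transfer cleaves the C1–S bond (loss of benzenesulfinate, protonation of the C1 anion) and the benzylic C–O bond in the same operation, while the isolated trisubstituted alkene and the silyl ether are not reduced.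

Step 22
Reactants: 27 primary alcohol; 28 docosanoic acid
Product: 29 (3R)-3-{[(tert-butyldimethylsilyl)oxy]methyl}-5-[(1S,2R,4aR,8aR)-1,2,4a,5-tetramethyl-1,2,3,4,4a,7,8,8a-octahydronaphthalen-1-yl]pentyl docosanoate
Conditions: DCC, DMAP, CH2Cl2, rt
Reagents that add atoms: none
Why: Steglich esterification (O-acylisourea, DMAP acyl transfer) of the only free hydroxyl (O15) with the fatty acid.

Step 23
Reactants: 29 silyl ether ester
Product: 30 (3R)-3-(hydroxymethyl)-5-[(1S,2R,4aR,8aR)-1,2,4a,5-tetramethyl-1,2,3,4,4a,7,8,8a-octahydronaphthalen-1-yl]pentyl docosanoate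
Conditions: HF·pyridine, pyridine, THF, 0 °C → rt
Reagents that add atoms: none
Why: Fluoride-mediated cleavage of the primary silyl ether under buffered conditions that leave the ester in place and should not cause acyl migration or alkene isomerisation, giving the target.

**Compound list**
1 | 4-(benzyloxy)butanoic acid | OC(=O)CCCOCc1ccccc1 | starting material
2 | (4R)-4-benzyl-1,3-oxazolidin-2-one | O=C1N[C@H](Cc2ccccc2)CO1 | starting material
3 | (4R)-4-benzyl-3-[4-(benzyloxy)butanoyl]-1,3-oxazolidin-2-one | O=C(CCCOCc1ccccc1)N1C(=O)OC[C@H]1Cc1ccccc1 | intermediate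
4 | (4R)-4-benzyl-3-[(2R)-2-[2-(benzyloxy)ethyl]pent-4-enoyl]-1,3-oxazolidin-2-one | C=CC[C@H](CCOCc1ccccc1)C(=O)N1C(=O)OC[C@H]1Cc1ccccc1 | intermediate
5 | (2R)-2-[2-(benzyloxy)ethyl]pent-4-en-1-ol | C=CC[C@H](CCOCc1ccccc1)CO | intermediate
6 | {[(2R)-2-[2-(benzyloxy)ethyl]pent-4-en-1-yl]oxy}(tert-butyl)dimethylsilane | C=CC[C@H](CCOCc1ccccc1)CO[Si](C)(C)C(C)(C)C | intermediate
7 | (3S)-5-(benzyloxy)-3-{[(tert-butyldimethylsilyl)oxy]methyl}pentanal (not isolated) | O=CC[C@H](CCOCc1ccccc1)CO[Si](C)(C)C(C)(C)C | intermediate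
8 | (3R)-5-(benzyloxy)-3-{[(tert-butyldimethylsilyl)oxy]methyl}pentan-1-ol | OCC[C@H](CCOCc1ccccc1)CO[Si](C)(C)C(C)(C)C | intermediate
9 | {[(2S)-2-[2-(benzyloxy)ethyl]-4-iodobutyl]oxy}(tert-butyl)dimethylsilane | ICC[C@H](CCOCc1ccccc1)CO[Si](C)(C)C(C)(C)C | intermediate
10 | (4S)-4-methyloxolan-2-one | O=C1C[C@H](C)CO1 | starting material
11 | (3S,4S)-3,4-dimethyloxolan-2-one | C[C@H]1[C@H](C)COC1=O | intermediate
12 | (3S,4S)-3-[(3R)-5-(benzyloxy)-3-{[(tert-butyldimethylsilyl)oxy]methyl}pentyl]-3,4-dimethyloxolan-2-one | c1ccccc1COCC[C@H](CO[Si](C)(C)C(C)(C)C)CC[C@@]1(C)[C@H](C)COC1=O | intermediate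
13 | (2S,3S)-2-[(3R)-5-(benzyloxy)-3-{[(tert-butyldimethylsilyl)oxy]methyl}pentyl]-2,3-dimethylbutane-1,4-diol | c1ccccc1COCC[C@H](CO[Si](C)(C)C(C)(C)C)CC[C@](C)(CO)[C@H](C)CO | intermediate
14 | (3S,4S)-4-[(3R)-5-(benzyloxy)-3-{[(tert-butyldimethylsilyl)oxy]methyl}pentyl]-3,4-dimethyloxolan-2-one | c1ccccc1COCC[C@H](CO[Si](C)(C)C(C)(C)C)CC[C@]1(C)COC(=O)[C@H]1C | intermediate
15 | (3S,4S)-4-[(3R)-5-(benzyloxy)-3-{[(tert-butyldimethylsilyl)oxy]methyl}pentyl]-3,4-dimethyloxolan-2-ol (anomer mixture) | c1ccccc1COCC[C@H](CO[Si](C)(C)C(C)(C)C)CC[C@]1(C)COC(O)[C@H]1C | intermediate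
16 | (2S,3R)-2-[(3R)-5-(benzyloxy)-3-{[(tert-butyldimethylsilyl)oxy]methyl}pentyl]-2,3-dimethylpent-4-en-1-ol | c1ccccc1COCC[C@H](CO[Si](C)(C)C(C)(C)C)CC[C@](C)(CO)[C@H](C)C=C | intermediate
17 | methyl 2-methyl-3-oxobutanoate | COC(=O)C(C)C(C)=O | starting material
18 | methyl (2E)-2-methyl-3-{[(trifluoromethyl)sulfonyl]oxy}but-2-enoate | COC(=O)/C(C)=C(/OS(=O)(=O)C(F)(F)F)C | intermediate
19 | 9-BBN adduct of 16 with boron on C6 and the C10 oxygen as its 9-BBN borinate (not isolated) | c1ccccc1COCC[C@H](CO[Si](C)(C)C(C)(C)C)CC[C@](C)(COB1C2CCCC1CCC2)[C@H](C)CCB1C2CCCC1CCC2 | intermediate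
20 | methyl (2E,6R,7S,10R)-12-(benzyloxy)-10-{[(tert-butyldimethylsilyl)oxy]methyl}-7-(hydroxymethyl)-2,3,6,7-tetramethyldodec-2-enoate | c1ccccc1COCC[C@H](CO[Si](C)(C)C(C)(C)C)CC[C@](C)(CO)[C@H](C)CC/C(C)=C(/C(=O)OC)C | intermediate
21 | (2E,6R,7S,10R)-12-(benzyloxy)-10-{[(tert-butyldimethylsilyl)oxy]methyl}-7-(hydroxymethyl)-2,3,6,7-tetramethyldodec-2-en-1-ol | c1ccccc1COCC[C@H](CO[Si](C)(C)C(C)(C)C)CC[C@](C)(CO)[C@H](C)CC/C(C)=C(/CO)C | intermediate
22 | (2E,6R,7S,10R)-12-(benzyloxy)-10-{[(tert-butyldimethylsilyl)oxy]methyl}-7-(hydroxymethyl)-2,3,6,7-tetramethyldodec-2-enal | c1ccccc1COCC[C@H](CO[Si](C)(C)C(C)(C)C)CC[C@](C)(CO)[C@H](C)CC/C(C)=C(/C=O)C | intermediate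
23 | (2S,3R,6E)-2-[(3R)-5-(benzyloxy)-3-{[(tert-butyldimethylsilyl)oxy]methyl}pentyl]-2,3,6,7-tetramethylnona-6,8-dien-1-ol | c1ccccc1COCC[C@H](CO[Si](C)(C)C(C)(C)C)CC[C@](C)(CO)[C@H](C)CC/C(C)=C(/C=C)C | intermediate
24 | (2S,3R,6E)-2-[(3R)-5-(benzyloxy)-3-{[(tert-butyldimethylsilyl)oxy]methyl}pentyl]-2,3,6,7-tetramethylnona-6,8-dienal | c1ccccc1COCC[C@H](CO[Si](C)(C)C(C)(C)C)CC[C@](C)(C=O)[C@H](C)CC/C(C)=C(/C=C)C | intermediate
25 | {[(1E,3S,4R,7E)-3-[(3R)-5-(benzyloxy)-3-{[(tert-butyldimethylsilyl)oxy]methyl}pentyl]-3,4,7,8-tetramethyldeca-1,7,9-trien-1-yl]sulfonyl}benzene | c1ccccc1COCC[C@H](CO[Si](C)(C)C(C)(C)C)CC[C@](C)(/C=C/S(=O)(=O)c1ccccc1)[C@H](C)CC/C(C)=C(/C=C)C | intermediate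
26 | (1S,2R,4aR,8R,8aR)-1-[(3R)-5-(benzyloxy)-3-{[(tert-butyldimethylsilyl)oxy]methyl}pentyl]-1,2,4a,5-tetramethyl-8-(phenylsulfonyl)-1,2,3,4,4a,7,8,8a-octahydronaphthalene | c1ccccc1COCC[C@H](CO[Si](C)(C)C(C)(C)C)CC[C@@]1(C)[C@H](C)CC[C@@]2(C)C(C)=CC[C@@H](S(=O)(=O)c3ccccc3)[C@H]12 | intermediate
27 | (3R)-3-{[(tert-butyldimethylsilyl)oxy]methyl}-5-[(1S,2R,4aR,8aR)-1,2,4a,5-tetramethyl-1,2,3,4,4a,7,8,8a-octahydronaphthalen-1-yl]pentan-1-ol | OCC[C@H](CO[Si](C)(C)C(C)(C)C)CC[C@@]1(C)[C@H](C)CC[C@@]2(C)C(C)=CCC[C@H]12 | intermediate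
28 | docosanoic acid | CCCCCCCCCCCCCCCCCCCCCC(=O)O | starting material
29 | (3R)-3-{[(tert-butyldimethylsilyl)oxy]methyl}-5-[(1S,2R,4aR,8aR)-1,2,4a,5-tetramethyl-1,2,3,4,4a,7,8,8a-octahydronaphthalen-1-yl]pentyl docosanoate | CCCCCCCCCCCCCCCCCCCCCC(=O)OCC[C@H](CO[Si](C)(C)C(C)(C)C)CC[C@@]1(C)[C@H](C)CC[C@@]2(C)C(C)=CCC[C@H]12 | intermediate
30 | (3R)-3-(hydroxymethyl)-5-[(1S,2R,4aR,8aR)-1,2,4a,5-tetramethyl-1,2,3,4,4a,7,8,8a-octahydronaphthalen-1-yl]pentyl docosanoate | CCCCCCCCCCCCCCCCCCCCCC(=O)OCC[C@H](CO)CC[C@@]1(C)[C@H](C)CC[C@@]2(C)C(C)=CCC[C@H]12 | target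

**Step count**
Total steps: 23. Longest linear sequence: 21 steps (steps 1–6, 8–12 and 14–23, from acid 1).

**Steps most likely to fail**

Step 20. The cycloaddition may be too slow at the fully substituted diene terminus, so that [1,5]-hydrogen shift or polymerisation of the diene takes over, or closure may run through the syn (cis-fused) transition state. Fallback, from aldehyde 24 back to alcohol 27: 24 is olefinated with Ph3P=CHCHO (toluene, 80 °C) to the (E)-enal triene F1. Me2AlCl in CH2Cl2 at −78 °C then promotes a Lewis-acid-catalysed, endo-selective intramolecular Diels–Alder reaction at low temperature to the C1-formyl trans-decalin F2. Decarbonylation with RhCl(PPh3)3 (toluene, 110 °C) gives the benzyl ether decalin F3, and Na/NH3 debenzylation as in step 21 returns to 27.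

Step 8. SN2 displacement by the hindered, fully substituted enolate may be slow, with elimination of the iodide or proton transfer competing, and facial selectivity at C9 may be incomplete. Fallback, from lactone 11 and aldehyde 7 back to lactone 12: the C9–C11 bond is made by an aldol addition instead. The lithium enolate of 11 (THF, −78 °C) adds to 7, isolated after ozonolysis of 6 with PPh3 work-up, again anti to the C8 methyl, to give the β-hydroxy lactone F4 (carbinol epimers at C11). PhOC(S)Cl, pyridine and DMAP give the phenyl thionocarbonate F5, and Barton–McCombie deoxygenation (Bu3SnH, AIBN, toluene, 90 °C) returns to 12.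

Step 14. Transmetalation and reductive elimination toward a tetrasubstituted alkene may be slow, with β-hydride elimination or protodeboronation competing, and the (E) geometry set in step 13 may erode. Fallback, from alcohol 16 back to diol 21: 16 is capped (TESCl, imidazole) as the triethylsilyl ether F6, then hydroborated and iodinated (9-BBN; then I2, NaOMe) to the primary C6 iodide F7. Alkylation of dilithiated prop-2-yn-1-ol (THF/DMPU) gives the alkynol F8. Copper-catalysed anti-carbomagnesiation of this propargylic alcohol (MeMgBr, CuI, THF; then MeI) places C18 on C4 and C19 on C5 trans to each other and gives the (E)-allylic alcohol silyl ether F9, whose triethylsilyl group is removed (PPTS, MeOH, 0 °C) to return to 21.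

Further compounds
F1 | step 20 | (2E,4S,5R,8E)-4-[(3R)-5-(benzyloxy)-3-{[(tert-butyldimethylsilyl)oxy]methyl}pentyl]-4,5,8,9-tetramethylundeca-2,8,10-trienal | c1ccccc1COCC[C@H](CO[Si](C)(C)C(C)(C)C)CC[C@](C)(/C=C/C=O)[C@H](C)CC/C(C)=C(/C=C)C
F2 | step 20 | analogue of 26 with a formyl group in place of the phenylsulfonyl group on C1 (cis to H10) | c1ccccc1COCC[C@H](CO[Si](C)(C)C(C)(C)C)CC[C@@]1(C)[C@H](C)CC[C@@]2(C)C(C)=CC[C@@H](C=O)[C@H]12
F3 | step 20 | O15-benzyl ether of 27 | c1ccccc1COCC[C@H](CO[Si](C)(C)C(C)(C)C)CC[C@@]1(C)[C@H](C)CC[C@@]2(C)C(C)=CCC[C@H]12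
F4 | step 8 | 12 bearing a hydroxyl group on C11 (epimer mixture at C11) | c1ccccc1COCC[C@H](CO[Si](C)(C)C(C)(C)C)CC(O)[C@@]1(C)[C@H](C)COC1=O
F5 | step 8 | O-phenyl thionocarbonate of F4 | c1ccccc1COCC[C@H](CO[Si](C)(C)C(C)(C)C)CC(OC(=S)Oc2ccccc2)[C@@]1(C)[C@H](C)COC1=O
F6 | step 14 | triethylsilyl ether of 16 | c1ccccc1COCC[C@H](CO[Si](C)(C)C(C)(C)C)CC[C@](C)(CO[Si](CC)(CC)CC)[C@H](C)C=C
F7 | step 14 | C6 iodide from anti-Markovnikov hydroiodination of F6 | c1ccccc1COCC[C@H](CO[Si](C)(C)C(C)(C)C)CC[C@](C)(CO[Si](CC)(CC)CC)[C@H](C)CCI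
F8 | step 14 | alkynol with C5≡C4 triple bond and C3 hydroxymethyl, C10 triethylsilyl ether | c1ccccc1COCC[C@H](CO[Si](C)(C)C(C)(C)C)CC[C@](C)(CO[Si](CC)(CC)CC)[C@H](C)CCC#CCO
F9 | step 14 | C10 triethylsilyl ether of 21 | c1ccccc1COCC[C@H](CO[Si](C)(C)C(C)(C)C)CC[C@](C)(CO[Si](CC)(CC)CC)[C@H](C)CC/C(C)=C(/CO)C
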